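All constants stand for no real mixture; no experiment stands behind them.

The meeting opened on what a reader of this flask will see at 30 min.

electrophile 0.20 M; nucleophile 0.300 M; gas 27 mM (held); time 30 min

    gas ⇌ free base, rate k1*(csat - [free base]) (k1 = 2.3 min⁻¹, csat = 27 mM)
    crystals ⇌ acid set free, rate k2*(cs2 - [acid set free]) while solid is left; crystals form when [acid set free] > cs2 (cs2 = 0.10 M, k2 = 39 min⁻¹)
    nucleophile + acid set free ⇌ protonated nucleophile, settled at all times (K3 = 51 M⁻¹)
    electrophile + target → side product (k4 = 0.34 M⁻¹ min⁻¹)
    acid set free + free base ⇌ salt of the base, settled at all times (K5 = 3.5 × 10⁶ M⁻¹)
    electrophile + nucleophile → acid set free + target (k6 = 0.67 M⁻¹ min⁻¹)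

- percentages count the electrophile that a species holds: one side product counts as two
- acid set free is meant together with its crystals
- solid, in amounts per volume of the solution: crystals
- at the start none of free base is dissolved
- run time (flask): 30 min

- part of the electrophile that has reacted at 30 min
- share of the unused nucleophile that is free and not bound as protonated nucleophile, at 30 min

Minutes. The chair proposed to follow one molecule of electrophile and ask, at each encounter, which partner takes it. I put the answer into the fork ratio 1.97, the rate constant with nucleophile divided by the rate constant with target (the selectivity factor). I argued that it ties target to nucleophile without any clock. Call x the fraction of nucleophile left and y the target as a fraction of the nucleophile charge. Then y is the fork ratio over the fork ratio less one, times x raised to the inverse fork ratio, less x.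

Electrophile spent, in the same unit, is two for each nucleophile used, less y. At x = 0.444, y = 0.443 and the spending is 0.668, which matches the charge ratio of 0.667. So I held the electrophile to be the limiting reagent, ending near 66.5% target.

For the clock, I reckoned the electrophile's loss constant as 0.201 min⁻¹ at the start and 0.135 min⁻¹ at that end point, a decline. Held over the whole 30 min, the two constants give c of 98.3% and 99.8%, and I committed to that range.

On the acid, a colleague argued that at the start, with no free base dissolved, the gas delivers 0.0621 M min⁻¹ of free base, more than the 0.0402 M min⁻¹ of acid released then. Counting the acid released up to my end point as salt of the base, and taking free base at 27 mM, the colleague put free acid at that point near 1.76 × 10⁻⁶ M. That leaves 8.99 × 10⁻⁵ bound nucleophile per free one.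

The forecast, 98.7% and >99.9%, rested on the view that “free acid stays at the micromolar level”.

The flask gives 98.8% and >99.9%. At 30.0 min it holds nucleophile 45.1% of its charge and target 66.0% of the electrophile charged. With these readings and the fork ratio, an electrophile molecule still present goes to nucleophile with chance 66.9%.

In the neighbour charged with 0.18 M of nucleophile, the curve matches spending to charge at x = 0.200, the point where its electrophile is used up, with target 44.2% there. At 30 min that neighbour is short of that point: it stands at 90.1% reacted, with electrophile 9.92% left, nucleophile 25.1% of its charge and target 44.7%.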